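A direct plan would join the chromanone triflate A1 and the benzofuran-2-yl pinacol boronate A2 by Suzuki coupling to the biaryl ketone A3, then reduce and dehydrate the ketone to the bis-MOM chromene A4 and cleave both acetals with aqueous acid. Its weakest steps would be:
- Placing the prenyl group of A1 by O-allylation, Claisen rearrangement and cross-metathesis: with two protecting-group steps this is a long linear run-up that installs a single C5 unit, while the boronate branch builds an ester only to delete it by decarboxylation.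
- The Suzuki coupling: it forms the most hindered bond of the target, at an aryl carbon flanked by the prenyl group and the peri carbonyl, with a 2-heteroaryl boronate that protodeboronates readily.
- The endgame: ketone reduction and dehydration are redox steps spent on one alkene, and the final acid cleavage of the MOM ethers exposes an o-prenylphenol and a 2H-chromene to conditions that can close the prenyl group to a chroman.

**Retrosynthetic overview of the new route**
1. Cathafuran C ⇐ bis-silyl ether 22 ⇐ salicylaldehyde 18. The pyran ring is closed last: 2-methylpropenyl Grignard adds to the C4a–CHO group, and the resulting o-quinone methide closes O1–C2 by oxa-6π electrocyclisation.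
2. 18 ⇐ [4+2] benzannulation that builds the whole central benzene ring (C4a, C5, C6, C7, C8, C8a) from ynal 9 (alkyne C4a≡C5 carrying CHO and the benzofuran) and siloxydiene 16 (C8a–C8–C7–C6 carrying both oxygens and the prenyl group). New bonds: C4a–C8a and C5–C6.
3. Feature used: the central ring is pentasubstituted and its only free position, C8–H, lies between O1 and the 7-OH, which is where electrophilic or Claisen chemistry on a resorcinol would react first. Building the ring lets the polarity of the cycloaddition fix the substituents at C4a, C5 and C6.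
4. 9 ⇐ 2,4-dihydroxybenzaldehyde (gem-dibromoalkene, copper C–O closure of the furan, Sonogashira). 16 ⇐ methyl acetoacetate + prenyl bromide.
5. Ring order: furan → central benzene → pyran. The design needs no cross-coupling at the hindered biaryl bond, brings the prenyl group in as prenyl bromide on an acyclic keto ester, has no ketone redox, and ends with fluoride instead of acid.

Key step: step 8

Remark on the chemistry: the target has no stereocentre and no configurationally stable axis, so "single enantiomer" is taken as the one achiral compound. Enol ether geometries (14, 16, 21) and the transient sp3 centres of 17 and 20 are left undefined because they are lost.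

**Branch A: benzofuranyl ynal**

Step 1
Reactants: 1 2,4-dihydroxybenzaldehyde; 2 triisopropylsilyl chloride
Product: 3 2-hydroxy-4-(triisopropylsilyloxy)benzaldehyde
Conditions: TIPSCl (1.05 equiv), imidazole, CH2Cl2, 0 °C
Reagents that add atoms: triisopropylsilyl chloride (2), CC(C)[Si](Cl)(C(C)C)C(C)C
Why: Selective O-silylation; the 2-OH is held in a hydrogen bond to the aldehyde, so the more acidic, unhindered 4-OH should react.

Step 2
Reactants: 3 2-hydroxy-4-(triisopropylsilyloxy)benzaldehyde; 4 carbon tetrabromide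
Product: 5 2-(2,2-dibromovinyl)-5-(triisopropylsilyloxy)phenol
Conditions: CBr4, PPh3, Zn dust (2 equiv each, reagent pre-formed), CH2Cl2, rt
Reagents that add atoms: carbon tetrabromide (4), BrC(Br)(Br)Br
Why: Ramirez gem-dibromoolefination; the zinc-modified reagent avoids Ph3PBr2 and should tolerate the free phenol and the aryl silyl ether.

Step 3
Reactants: 5 2-(2,2-dibromovinyl)-5-(triisopropylsilyloxy)phenol; 6 prop-2-yn-1-ol
Product: 8 3-[6-(triisopropylsilyloxy)benzofuran-2-yl]prop-2-yn-1-ol, via 2-bromo-6-(triisopropylsilyloxy)benzofuran 7 (not isolated)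
Conditions: CuI (5 mol %), K3PO4, THF, 60 °C; then Pd(PPh3)2Cl2 (3 mol %), prop-2-yn-1-ol, i-Pr2NH, 50 °C, same flask
Reagents that add atoms: prop-2-yn-1-ol (6), C#CCO
Why: Copper-catalysed intramolecular Ullmann-type C–O coupling of the gem-dibromoalkene closes the furan ring to the 2-bromobenzofuran, which then undergoes Sonogashira coupling; the copper salt serves both stages.

Step 4
Reactants: 8 3-[6-(triisopropylsilyloxy)benzofuran-2-yl]prop-2-yn-1-ol
Product: 9 3-[6-(triisopropylsilyloxy)benzofuran-2-yl]prop-2-ynal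
Conditions: activated MnO2 (excess), CH2Cl2, rt
Reagents that add atoms: none
Why: MnO2 oxidation of an activated propargylic alcohol under neutral conditions that leave the silyl ether and the ynal untouched.

**Branch B: prenylated siloxydiene**

Step 5
Reactants: 10 methyl acetoacetate; 11 prenyl bromide (1-bromo-3-methylbut-2-ene)
Product: 12 methyl 7-methyl-3-oxooct-6-enoate
Conditions: NaH, THF, 0 °C; n-BuLi, 0 °C; prenyl bromide, 0 °C → rt; aq. HCl quench
Reagents that add atoms: prenyl bromide (11), CC(C)=CCBr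
Why: γ-Alkylation of the acetoacetate dianion; the more basic terminal carbanion reacts by SN2 at the primary carbon, so the prenyl unit is installed intact on an acyclic precursor.

Step 6
Reactants: 12 methyl 7-methyl-3-oxooct-6-enoate; 13 tert-butyldimethylsilyl triflate
Product: 14 methyl 3-(tert-butyldimethylsilyloxy)-7-methylocta-2,6-dienoate (E/Z mixture, geometry lost later)
Conditions: TBSOTf (1.1 equiv), Et3N, CH2Cl2, 0 °C
Reagents that add atoms: tert-butyldimethylsilyl triflate (13), CC(C)(C)[Si](C)(C)OS(=O)(=O)C(F)(F)F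
Why: Soft enolisation and O-silylation of the β-keto ester to the conjugated silyl enol ether; TBS is chosen so that this oxygen emerges from the key step as a robust aryl silyl ether.

Step 7
Reactants: 14 methyl 3-(tert-butyldimethylsilyloxy)-7-methylocta-2,6-dienoate; 15 chlorotrimethylsilane
Product: 16 3-(tert-butyldimethylsilyloxy)-1-methoxy-7-methyl-1-(trimethylsilyloxy)octa-1,3,6-triene (expected mainly 3Z; used crude under argon)
Conditions: LDA (commercial solution, 1.2 equiv), THF, −78 °C; TMSCl, −78 → 0 °C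
Reagents that add atoms: chlorotrimethylsilane (15), C[Si](C)(C)Cl
Why: γ-Deprotonation of the vinylogous ester and O-silylation of the dienolate, the standard preparation of 1-alkoxy-1,3-bis(silyloxy)dienes.

**Union and endgame**

Step 8
Reactants: 9 3-[6-(triisopropylsilyloxy)benzofuran-2-yl]prop-2-ynal; 16 3-(tert-butyldimethylsilyloxy)-1-methoxy-7-methyl-1-(trimethylsilyloxy)octa-1,3,6-triene (2 equiv)
Product: 18 4-(tert-butyldimethylsilyloxy)-2-hydroxy-5-(3-methylbut-2-en-1-yl)-6-[6-(triisopropylsilyloxy)benzofuran-2-yl]benzaldehyde, via 4-(tert-butyldimethylsilyloxy)-6-methoxy-3-(3-methylbut-2-en-1-yl)-2-[6-(triisopropylsilyloxy)benzofuran-2-yl]-6-(trimethylsilyloxy)cyclohexa-1,4-diene-1-carbaldehyde 17 (not isolated)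
Conditions: PhMe, 23 → 80 °C, Ar; then TFA (0.2 equiv), wet THF, 0 °C
Reagents that add atoms: none
Why: Normal-electron-demand Diels–Alder reaction of the 1,1,3-trioxygenated diene with the acetylenic aldehyde (concerted but asynchronous, or Michael addition followed by ring closure, with the same outcome) gives cyclohexa-1,4-diene 17, whose mixed silyl methyl ketal collapses on mild acid treatment with loss of methanol and trimethylsilanol to the chelated phenol of the new benzene ring. The closest known reaction type is the benzannulation of 1-alkoxy-1,3-bis(silyloxy)dienes with acetylenic ketones, esters and aldehydes to resorcinol derivatives and biaryls. The one ring closed is the central six-membered carbocycle, by intermolecular [4+2] cycloaddition forming C4a–C8a and C5–C6. No stereocentre survives, since the two sp3 carbons of 17 become aromatic. The step needs regioselectivity, secured by polarity: the nucleophilic C4 terminus of the diene (bearing the prenyl group) bonds to the β-carbon of the ynal (bearing the benzofuran) and the ketene acetal carbon to the α-carbon, which places CHO, benzofuran and prenyl on three adjacent carbons and leaves C8–H between the two oxygens. It also needs chemoselectivity for the activated alkyne over the aldehyde C=O, favoured by the absence of Lewis acid, and over the unactivated prenyl and benzofuran C2=C3 double bonds.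

Step 9
Reactants: 18 4-(tert-butyldimethylsilyloxy)-2-hydroxy-5-(3-methylbut-2-en-1-yl)-6-[6-(triisopropylsilyloxy)benzofuran-2-yl]benzaldehyde; 19 2-methylprop-1-enylmagnesium bromide
Product: 22 tert-butyl{[2,2-dimethyl-6-(3-methylbut-2-en-1-yl)-5-[6-(triisopropylsilyloxy)benzofuran-2-yl]-2H-chromen-7-yl]oxy}dimethylsilane, via 1-{4-(tert-butyldimethylsilyloxy)-2-hydroxy-5-(3-methylbut-2-en-1-yl)-6-[6-(triisopropylsilyloxy)benzofuran-2-yl]phenyl}-3-methylbut-2-en-1-ol 20 (not isolated), via 3-(tert-butyldimethylsilyloxy)-6-(3-methylbut-2-en-1-ylidene)-4-(3-methylbut-2-en-1-yl)-5-[6-(triisopropylsilyloxy)benzofuran-2-yl]cyclohexa-2,4-dien-1-one 21 (not isolated)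
Conditions: 2-methylprop-1-enylmagnesium bromide (3 equiv), THF, −20 → 0 °C; then AcOH (excess), 45 °C, same flask
Reagents that add atoms: 2-methylprop-1-enylmagnesium bromide (19), CC(C)=C[Mg]Br
Why: Grignard 1,2-addition to the salicylaldehyde (the first equivalent forms the magnesium phenoxide), then acid-promoted loss of water from the o-hydroxybenzylic allylic carbinol gives the o-quinone methide, a 1-oxatriene that closes the pyran ring by oxa-6π electrocyclisation with rearomatisation. The 7-O-silyl ether prevents acid cyclisation of the prenyl group.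

Step 10
Reactants: 22 tert-butyl{[2,2-dimethyl-6-(3-methylbut-2-en-1-yl)-5-[6-(triisopropylsilyloxy)benzofuran-2-yl]-2H-chromen-7-yl]oxy}dimethylsilane
Product: 23 Cathafuran C, 5-(6-hydroxybenzofuran-2-yl)-2,2-dimethyl-6-(3-methylbut-2-en-1-yl)-2H-chromen-7-ol
Conditions: TBAF (2.4 equiv), AcOH (2.4 equiv), THF, 0 °C → rt, Ar
Reagents that add atoms: none
Why: Buffered fluoride cleavage of both aryl silyl ethers; no acid is used, so the o-prenylphenol and the 2H-chromene should not be at risk.

**Compound list**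
1 | 2,4-dihydroxybenzaldehyde | O=Cc1ccc(O)cc1O | starting material
2 | triisopropylsilyl chloride | CC(C)[Si](Cl)(C(C)C)C(C)C | starting material
3 | 2-hydroxy-4-(triisopropylsilyloxy)benzaldehyde | O=Cc1ccc(O[Si](C(C)C)(C(C)C)C(C)C)cc1O | intermediate
4 | carbon tetrabromide | BrC(Br)(Br)Br | starting material
5 | 2-(2,2-dibromovinyl)-5-(triisopropylsilyloxy)phenol | Oc1cc(O[Si](C(C)C)(C(C)C)C(C)C)ccc1C=C(Br)Br | intermediate
6 | prop-2-yn-1-ol | C#CCO | starting material
7 | 2-bromo-6-(triisopropylsilyloxy)benzofuran | Brc1cc2ccc(O[Si](C(C)C)(C(C)C)C(C)C)cc2o1 | intermediate (not isolated)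
8 | 3-[6-(triisopropylsilyloxy)benzofuran-2-yl]prop-2-yn-1-ol | OCC#Cc1cc2ccc(O[Si](C(C)C)(C(C)C)C(C)C)cc2o1 | intermediate
9 | 3-[6-(triisopropylsilyloxy)benzofuran-2-yl]prop-2-ynal | O=CC#Cc1cc2ccc(O[Si](C(C)C)(C(C)C)C(C)C)cc2o1 | intermediate
10 | methyl acetoacetate | COC(=O)CC(C)=O | starting material
11 | prenyl bromide | CC(C)=CCBr | starting material
12 | methyl 7-methyl-3-oxooct-6-enoate | COC(=O)CC(=O)CCC=C(C)C | intermediate
13 | tert-butyldimethylsilyl triflate | CC(C)(C)[Si](C)(C)OS(=O)(=O)C(F)(F)F | starting material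
14 | methyl 3-(tert-butyldimethylsilyloxy)-7-methylocta-2,6-dienoate | COC(=O)C=C(O[Si](C)(C)C(C)(C)C)CCC=C(C)C | intermediate
15 | chlorotrimethylsilane | C[Si](C)(C)Cl | starting material
16 | 3-(tert-butyldimethylsilyloxy)-1-methoxy-7-methyl-1-(trimethylsilyloxy)octa-1,3,6-triene | COC(O[Si](C)(C)C)=CC(O[Si](C)(C)C(C)(C)C)=CCC=C(C)C | intermediate
17 | 4-(tert-butyldimethylsilyloxy)-6-methoxy-3-(3-methylbut-2-en-1-yl)-2-[6-(triisopropylsilyloxy)benzofuran-2-yl]-6-(trimethylsilyloxy)cyclohexa-1,4-diene-1-carbaldehyde (diastereomer mixture) | COC1(O[Si](C)(C)C)C=C(O[Si](C)(C)C(C)(C)C)C(CC=C(C)C)C(c2cc3ccc(O[Si](C(C)C)(C(C)C)C(C)C)cc3o2)=C1C=O | intermediate (not isolated)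
18 | 4-(tert-butyldimethylsilyloxy)-2-hydroxy-5-(3-methylbut-2-en-1-yl)-6-[6-(triisopropylsilyloxy)benzofuran-2-yl]benzaldehyde | O=Cc1c(O)cc(O[Si](C)(C)C(C)(C)C)c(CC=C(C)C)c1-c1cc2ccc(O[Si](C(C)C)(C(C)C)C(C)C)cc2o1 | intermediate
19 | 2-methylprop-1-enylmagnesium bromide | CC(C)=C[Mg]Br | starting material
20 | 1-{4-(tert-butyldimethylsilyloxy)-2-hydroxy-5-(3-methylbut-2-en-1-yl)-6-[6-(triisopropylsilyloxy)benzofuran-2-yl]phenyl}-3-methylbut-2-en-1-ol (racemic) | CC(C)=CC(O)c1c(O)cc(O[Si](C)(C)C(C)(C)C)c(CC=C(C)C)c1-c1cc2ccc(O[Si](C(C)C)(C(C)C)C(C)C)cc2o1 | intermediate (not isolated)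
21 | 3-(tert-butyldimethylsilyloxy)-6-(3-methylbut-2-en-1-ylidene)-4-(3-methylbut-2-en-1-yl)-5-[6-(triisopropylsilyloxy)benzofuran-2-yl]cyclohexa-2,4-dien-1-one (o-quinone methide) | CC(C)=CC=C1C(=O)C=C(O[Si](C)(C)C(C)(C)C)C(CC=C(C)C)=C1c1cc2ccc(O[Si](C(C)C)(C(C)C)C(C)C)cc2o1 | intermediate (not isolated)
22 | tert-butyl{[2,2-dimethyl-6-(3-methylbut-2-en-1-yl)-5-[6-(triisopropylsilyloxy)benzofuran-2-yl]-2H-chromen-7-yl]oxy}dimethylsilane | CC(C)=CCc1c(O[Si](C)(C)C(C)(C)C)cc2c(c1-c1cc3ccc(O[Si](C(C)C)(C(C)C)C(C)C)cc3o1)C=CC(C)(C)O2 | intermediate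
23 | Cathafuran C | CC(C)=CCc1c(O)cc2c(c1-c1cc3ccc(O)cc3o1)C=CC(C)(C)O2 | target

**Totals**
Total steps: 10. Longest linear sequence: 7 (steps 1–4, 8–10).

**Steps most likely to fail**

1. Step 8. The ketene acetal terminus of the diene may add to the aldehyde carbonyl (aldol or hetero-Diels–Alder), or the ynal may oligomerise on heating before the doubly substituted alkyne and diene termini combine. The fallback sets out from 9 and returns at 18, and swaps the aldehyde for an ester that the diene cannot attack, so the cycloaddition can be forced. Pinnick oxidation of 9 would give 3-[6-(triisopropylsilyloxy)benzofuran-2-yl]propiolic acid F1, and methylation with trimethylsilyldiazomethane its methyl ester F2. Cycloaddition of F2 with 16 in xylene at 130 °C would give methyl 4-(tert-butyldimethylsilyloxy)-6-methoxy-3-(3-methylbut-2-en-1-yl)-2-[6-(triisopropylsilyloxy)benzofuran-2-yl]-6-(trimethylsilyloxy)cyclohexa-1,4-diene-1-carboxylate F3. The same mild acid treatment would aromatise it to methyl 4-(tert-butyldimethylsilyloxy)-2-hydroxy-5-(3-methylbut-2-en-1-yl)-6-[6-(triisopropylsilyloxy)benzofuran-2-yl]benzoate F4. DIBAL-H reduction would give 5-(tert-butyldimethylsilyloxy)-2-(hydroxymethyl)-4-(3-methylbut-2-en-1-yl)-3-[6-(triisopropylsilyloxy)benzofuran-2-yl]phenol F5, and MnO2 oxidation of the benzylic alcohol would return to 18.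

2. Step 9. Addition to the hindered aldehyde of the magnesium phenoxide may stall, or the ionised carbinol may be captured at carbon (C3 of the benzofuran or the prenyl alkene) in a Friedel–Crafts-type closure instead of closing through oxygen. The fallback sets out from 18 and returns at 22, and uses neither an organomagnesium reagent nor acid. An amine-mediated Petasis reaction of 18 with (2-methylprop-1-enyl)boronic acid and dibenzylamine in dioxane at 90 °C would give 5-(tert-butyldimethylsilyloxy)-2-[1-(dibenzylamino)-3-methylbut-2-en-1-yl]-4-(3-methylbut-2-en-1-yl)-3-[6-(triisopropylsilyloxy)benzofuran-2-yl]phenol F6. Thermal loss of dibenzylamine from F6 would give the o-quinone methide 21, which electrocyclises to 22.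

3. Step 3. Palladium may insert into uncyclised dibromoalkene and couple twice to an enediyne, the alkynol may dimerise oxidatively under copper, or phosphate may cleave the aryl silyl ether. The fallback sets out from 3 (with 6) and returns at 8, and closes the furan by hydroalkoxylation of a diyne instead of C–O cross-coupling. Seyferth–Gilbert homologation of 3 with the Ohira–Bestmann reagent (K2CO3, MeOH, 0 °C → rt) would give 2-ethynyl-5-(triisopropylsilyloxy)phenol F7. Bromination of 6 (NBS, AgNO3 cat., acetone) would give 3-bromoprop-2-yn-1-ol F8. Cadiot–Chodkiewicz coupling of F7 with F8 (CuCl, NH2OH·HCl, n-BuNH2) would give 5-[2-hydroxy-4-(triisopropylsilyloxy)phenyl]penta-2,4-diyn-1-ol F9. Its 5-endo-dig cyclisation (CuI, Et3N, 60 °C) would deliver 8.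

**Further compounds**
F1 | step 8 | 3-[6-(triisopropylsilyloxy)benzofuran-2-yl]propiolic acid | OC(=O)C#Cc1cc2ccc(O[Si](C(C)C)(C(C)C)C(C)C)cc2o1
F2 | step 8 | methyl 3-[6-(triisopropylsilyloxy)benzofuran-2-yl]propiolate | COC(=O)C#Cc1cc2ccc(O[Si](C(C)C)(C(C)C)C(C)C)cc2o1
F3 | step 8 | methyl 4-(tert-butyldimethylsilyloxy)-6-methoxy-3-(3-methylbut-2-en-1-yl)-2-[6-(triisopropylsilyloxy)benzofuran-2-yl]-6-(trimethylsilyloxy)cyclohexa-1,4-diene-1-carboxylate | COC(=O)C1=C(c2cc3ccc(O[Si](C(C)C)(C(C)C)C(C)C)cc3o2)C(CC=C(C)C)C(O[Si](C)(C)C(C)(C)C)=CC1(OC)O[Si](C)(C)C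
F4 | step 8 | methyl 4-(tert-butyldimethylsilyloxy)-2-hydroxy-5-(3-methylbut-2-en-1-yl)-6-[6-(triisopropylsilyloxy)benzofuran-2-yl]benzoate | COC(=O)c1c(O)cc(O[Si](C)(C)C(C)(C)C)c(CC=C(C)C)c1-c1cc2ccc(O[Si](C(C)C)(C(C)C)C(C)C)cc2o1
F5 | step 8 | 5-(tert-butyldimethylsilyloxy)-2-(hydroxymethyl)-4-(3-methylbut-2-en-1-yl)-3-[6-(triisopropylsilyloxy)benzofuran-2-yl]phenol | OCc1c(O)cc(O[Si](C)(C)C(C)(C)C)c(CC=C(C)C)c1-c1cc2ccc(O[Si](C(C)C)(C(C)C)C(C)C)cc2o1
F6 | step 9 | 5-(tert-butyldimethylsilyloxy)-2-[1-(dibenzylamino)-3-methylbut-2-en-1-yl]-4-(3-methylbut-2-en-1-yl)-3-[6-(triisopropylsilyloxy)benzofuran-2-yl]phenol | CC(C)=CC(N(Cc1ccccc1)Cc1ccccc1)c1c(O)cc(O[Si](C)(C)C(C)(C)C)c(CC=C(C)C)c1-c1cc2ccc(O[Si](C(C)C)(C(C)C)C(C)C)cc2o1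
F7 | step 3 | 2-ethynyl-5-(triisopropylsilyloxy)phenol | C#Cc1ccc(O[Si](C(C)C)(C(C)C)C(C)C)cc1O
F8 | step 3 | 3-bromoprop-2-yn-1-ol | OCC#CBr
F9 | step 3 | 5-[2-hydroxy-4-(triisopropylsilyloxy)phenyl]penta-2,4-diyn-1-ol | OCC#CC#Cc1ccc(O[Si](C(C)C)(C(C)C)C(C)C)cc1O
A1 | direct plan | 7-(methoxymethoxy)-2,2-dimethyl-6-(3-methylbut-2-en-1-yl)-4-oxochroman-5-yl trifluoromethanesulfonate | CC1(C)CC(=O)c2c(OS(=O)(=O)C(F)(F)F)c(CC=C(C)C)c(OCOC)cc2O1
A2 | direct plan | 2-[6-(methoxymethoxy)benzofuran-2-yl]-4,4,5,5-tetramethyl-1,3,2-dioxaborolane | COCOc1ccc2cc(B3OC(C)(C)C(C)(C)O3)oc2c1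
A3 | direct plan | 5-[6-(methoxymethoxy)benzofuran-2-yl]-7-(methoxymethoxy)-2,2-dimethyl-6-(3-methylbut-2-en-1-yl)chroman-4-one | CC1(C)CC(=O)c2c(-c3cc4ccc(OCOC)cc4o3)c(CC=C(C)C)c(OCOC)cc2O1
A4 | direct plan | 6-(methoxymethoxy)-2-[7-(methoxymethoxy)-2,2-dimethyl-6-(3-methylbut-2-en-1-yl)-2H-chromen-5-yl]benzofuran | CC1(C)C=Cc2c(-c3cc4ccc(OCOC)cc4o3)c(CC=C(C)C)c(OCOC)cc2O1
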